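**Retrosynthetic overview**

1. The dioxane ring is the only ring made and is closed last, at O1–C2: a ring-A phenol closes onto a syringyl benzylic carbinol through the p-quinone methide, giving the trans (2R,3R) ring under thermodynamic control from the fixed C3.
2. O4–C3 comes from a Mitsunobu inversion of an (S)-α-hydroxy ketone by the 4-OH of 5-hydroxyvanillin. The CHO group directs that regiochemistry and then becomes the (E)-propenyl group (Takai–Utimoto).
3. The key C2–C3 bond joins two aldehyde carbons: the carbonyl carbon of protected syringaldehyde reacts as an acyl anion (enzyme-bound Breslow enaminol) and adds to acetaldehyde in an asymmetric cross-acyloin coupling that sets C3 in the same step.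
4. Order: C–C bond (step 2), aryl ether (step 3), propenyl (step 4), reduction and deprotection (step 5), dioxane ring (step 6).

Assumption: recombinant benzoylformate decarboxylase from Pseudomonas putida is expressed by standard methods and counts as a catalyst, not a starting material; the target is the trans-(2R,3R) isomer that the SMILES encodes.

**Route**

Step 1
Reactants: 1 syringaldehyde (4-hydroxy-3,5-dimethoxybenzaldehyde); 2 acetic anhydride
Product: 3 4-formyl-2,6-dimethoxyphenyl acetate
Conditions: Ac2O (1.2 equiv), Et3N (1.5 equiv), DMAP (2 mol %), CH2Cl2, 0 °C → rt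
Reagents that add atoms: acetic anhydride (2), CC(=O)OC(C)=O
Why: DMAP-catalysed O-acylation of the only hydroxyl masks the syringyl phenol for the Mitsunobu step with a group that is small enough for the enzyme pocket and that comes off in the same flask as the later ketone reduction.

Step 2
Reactants: 3 4-formyl-2,6-dimethoxyphenyl acetate; 4 acetaldehyde
Product: 6 (S)-4-(2-hydroxypropanoyl)-2,6-dimethoxyphenyl acetate, via ThDP-bound Breslow enaminol 5 (not isolated)
Conditions: benzoylformate decarboxylase (Pseudomonas putida, purified), thiamine diphosphate (0.5 mM), MgSO4 (2.5 mM), KH2PO4/K2HPO4 buffer (50 mM, pH 6.5), DMSO (20% v/v), MeCHO (10 equiv, fed in portions), 20 °C, 24–48 h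
Reagents that add atoms: acetaldehyde (4), CC=O
Why: In this enzymatic cross-acyloin (benzoin-type) carboligation the thiamine diphosphate ylide adds to the aryl aldehyde to give the nucleophilic enaminol 5 (an acyl anion equivalent), which attacks acetaldehyde held in the small pocket of the active site so that the new carbinol centre (the future C3) is formed as (S), as this enzyme does for benzaldehyde and for meta- and para-substituted benzaldehydes (typically 90–99% ee), the 3,4,5-trioxygenated substrate being an extrapolation of that scope.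

Step 3
Reactants: 6 (S)-4-(2-hydroxypropanoyl)-2,6-dimethoxyphenyl acetate; 7 5-hydroxyvanillin (3,4-dihydroxy-5-methoxybenzaldehyde)
Product: 8 4-[(2R)-2-(4-formyl-2-hydroxy-6-methoxyphenoxy)propanoyl]-2,6-dimethoxyphenyl acetate
Conditions: PPh3 (1.3 equiv), DIAD (1.3 equiv), 7 (1.2 equiv), THF, 0 °C → rt
Reagents that add atoms: 3,4-dihydroxy-5-methoxybenzaldehyde (7), COc1cc(C=O)cc(O)c1O
Why: In this Mitsunobu etherification the phenol para to the formyl group is the more acidic one (pKa about 7.5 against about 9.5) and is therefore the one that is deprotonated and alkylated, and the SN2 displacement at the lactate-like α-keto carbinol inverts (S) to (R) under near-neutral conditions that do not enolise the ketone.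

Step 4
Reactants: 8 4-[(2R)-2-(4-formyl-2-hydroxy-6-methoxyphenoxy)propanoyl]-2,6-dimethoxyphenyl acetate; 9 1,1-diiodoethane
Product: 10 4-[(2R)-2-{2-hydroxy-6-methoxy-4-[(E)-prop-1-enyl]phenoxy}propanoyl]-2,6-dimethoxyphenyl acetate
Conditions: CH3CHI2 (2.5 equiv), CrCl2 (10 equiv), DMF (10 equiv), THF, 0 °C → rt
Reagents that add atoms: 1,1-diiodoethane (9), CC(I)I
Why: In this Takai–Utimoto ethylidenation the geminal dichromium reagent adds to the aldehyde only (aryl ketone and aryl acetate are left alone), is non-basic so the α-aryloxy ketone centre is not enolised, and gives the (E)-alkene by anti elimination (E:Z about 9:1 or better, the Z isomer being removed on AgNO3-doped silica or by crystallising 13), the excess covering the reagent quenched by the free phenol.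

Step 5
Reactants: 10 4-[(2R)-2-{2-hydroxy-6-methoxy-4-[(E)-prop-1-enyl]phenoxy}propanoyl]-2,6-dimethoxyphenyl acetate
Product: 12 4-[(1RS,2R)-1-hydroxy-2-{2-hydroxy-6-methoxy-4-[(E)-prop-1-enyl]phenoxy}propyl]-2,6-dimethoxyphenol (C1 epimer mixture), via acetate-protected benzylic alcohol 11 (not isolated)
Conditions: NaBH4 (1.5 equiv), THF/MeOH (4:1), −20 °C; then K2CO3 (0.2 equiv), MeOH, rt; aq NH4Cl
Reagents that add atoms: none
Why: Borohydride reduction of the aryl ketone is fast at low temperature (faster than enolisation, so C2 of the chain stays R), the configuration of the new carbinol centre does not matter because it is erased in step 6, and base-catalysed methanolysis (transesterification) of the aryl acetate then frees the syringyl phenol in the same flask.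

Step 6
Reactants: 12 4-[(1RS,2R)-1-hydroxy-2-{2-hydroxy-6-methoxy-4-[(E)-prop-1-enyl]phenoxy}propyl]-2,6-dimethoxyphenol
Product: 13 4-[(2R,3R)-5-methoxy-3-methyl-7-[(E)-prop-1-enyl]-2,3-dihydro-1,4-benzodioxin-2-yl]-2,6-dimethoxyphenol (CNP0227775.1)
Conditions: TsOH·H2O (10 mol %), CH2Cl2 (0.01 M), 4 Å MS, 0 °C → rt, 1–2 h
Reagents that add atoms: none
Why: Acid-catalysed dehydrative cyclisation ionises the p-hydroxybenzylic alcohol to the syringyl p-quinone methide (benzylic cation) that the ring-A phenol traps in a six-membered ring closure; because the closure is reversible both epimers of 12 converge on the trans dioxane with aryl and methyl equatorial, which with the fixed (3R) centre means (2R) (typically at least 5:1 trans:cis, the minor cis isomer being separated or re-equilibrated), while catalytic acid at room temperature is too weak to protonate the propenyl group.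

**Compound list**

1 | syringaldehyde (4-hydroxy-3,5-dimethoxybenzaldehyde) | COc1cc(C=O)cc(OC)c1O | starting material
2 | acetic anhydride | CC(=O)OC(C)=O | starting material
3 | 4-formyl-2,6-dimethoxyphenyl acetate | COc1cc(C=O)cc(OC)c1OC(C)=O | intermediate
4 | acetaldehyde | CC=O | starting material
5 | Breslow enaminol of 3 on thiamine diphosphate (enzyme-bound) | Cc1ncc(CN2C(C)=C(CCOP(=O)(O)OP(=O)(O)O)SC2=C(O)c2cc(OC)c(OC(C)=O)c(OC)c2)c(N)n1 | intermediate (not isolated)
6 | (S)-4-(2-hydroxypropanoyl)-2,6-dimethoxyphenyl acetate | C[C@H](O)C(=O)c1cc(OC)c(OC(C)=O)c(OC)c1 | intermediate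
7 | 5-hydroxyvanillin (3,4-dihydroxy-5-methoxybenzaldehyde) | COc1cc(C=O)cc(O)c1O | starting material
8 | 4-[(2R)-2-(4-formyl-2-hydroxy-6-methoxyphenoxy)propanoyl]-2,6-dimethoxyphenyl acetate | C[C@@H](Oc1c(O)cc(C=O)cc1OC)C(=O)c1cc(OC)c(OC(C)=O)c(OC)c1 | intermediate
9 | 1,1-diiodoethane | CC(I)I | starting material
10 | 4-[(2R)-2-{2-hydroxy-6-methoxy-4-[(E)-prop-1-enyl]phenoxy}propanoyl]-2,6-dimethoxyphenyl acetate | C/C=C/c1cc(O)c(O[C@H](C)C(=O)c2cc(OC)c(OC(C)=O)c(OC)c2)c(OC)c1 | intermediate
11 | 4-[(1RS,2R)-1-hydroxy-2-{2-hydroxy-6-methoxy-4-[(E)-prop-1-enyl]phenoxy}propyl]-2,6-dimethoxyphenyl acetate | C/C=C/c1cc(O)c(O[C@H](C)C(O)c2cc(OC)c(OC(C)=O)c(OC)c2)c(OC)c1 | intermediate (not isolated)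
12 | 4-[(1RS,2R)-1-hydroxy-2-{2-hydroxy-6-methoxy-4-[(E)-prop-1-enyl]phenoxy}propyl]-2,6-dimethoxyphenol | C/C=C/c1cc(O)c(O[C@H](C)C(O)c2cc(OC)c(O)c(OC)c2)c(OC)c1 | intermediate
13 | 4-[(2R,3R)-5-methoxy-3-methyl-7-[(E)-prop-1-enyl]-2,3-dihydro-1,4-benzodioxin-2-yl]-2,6-dimethoxyphenol | C/C=C/c1cc(OC)c2c(c1)O[C@H](c1cc(OC)c(O)c(OC)c1)[C@@H](C)O2 | target

**Totals and risks**

Total step count: 6. Longest linear sequence: 6 steps (1 → 3 → 6 → 8 → 10 → 12 → 13); 7 enters as bought material in step 3.

The three steps most likely to fail are steps 2, 3 and 4.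

Step 2 may fail because the enzyme has not been shown to accept a 3,4,5-trioxygenated benzaldehyde, its enantioselectivity may drop, and the aryl acetate may hydrolyse slowly in the buffer. The fallback sets out from 3 and uses the (R)-selective benzaldehyde lyase from Pseudomonas fluorescens (thiamine diphosphate, MgSO4, buffer pH 7, 20% DMSO, excess acetaldehyde). This enzyme has a wider pocket and a broad scope with polymethoxylated benzaldehydes, and it gives (R)-4-(2-hydroxypropanoyl)-2,6-dimethoxyphenyl acetate F1. Because F1 has the wrong configuration for a single inversion, it is turned with inversion into (S)-4-(2-chloropropanoyl)-2,6-dimethoxyphenyl acetate F2 (PPh3, CCl4, CH2Cl2, 0 °C → rt). F2 then alkylates the more acidic 4-OH of 7 with a second inversion (KHCO3, DMF, rt), and the route is rejoined at 8.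

Step 3 may fail because the phenol is flanked on both sides and the alcohol is secondary, so the Mitsunobu reaction may be slow, may touch the 3-OH, or may transfer some acetyl. The fallback sets out from 6, which is converted with retention into (S)-1-(4-acetoxy-3,5-dimethoxyphenyl)-1-oxopropan-2-yl methanesulfonate F3 (MsCl, Et3N, CH2Cl2, −20 °C). The α-keto mesylate is then displaced with inversion by the 4-phenoxide of 7 under weak-base conditions that are selective for the phenol para to the aldehyde (KHCO3 or Li2CO3, DMF, rt), and the route is rejoined at 8.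

Step 4 may fail because the substrate carries a free phenol and an α-aryloxy ketone and the E:Z ratio may be insufficient. The fallback sets out from 8, moves the olefination to the end, and also keeps the propenyl group out of the acid step:

- The aldehyde is masked (HC(OMe)3, PPTS cat., MeOH, rt) as 4-[(2R)-2-[4-(dimethoxymethyl)-2-hydroxy-6-methoxyphenoxy]propanoyl]-2,6-dimethoxyphenyl acetate F4.
- Reduction and deacetylation as in step 5 (NaBH4, THF/MeOH; then K2CO3, MeOH) give 4-[(1RS,2R)-2-[4-(dimethoxymethyl)-2-hydroxy-6-methoxyphenoxy]-1-hydroxypropyl]-2,6-dimethoxyphenol F5.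
- Aqueous acid (TsOH·H2O cat., THF/H2O, rt) unmasks the aldehyde and closes the trans dioxane ring to (2R,3R)-2-(4-hydroxy-3,5-dimethoxyphenyl)-5-methoxy-3-methyl-2,3-dihydro-1,4-benzodioxine-7-carbaldehyde F6.
- An (E)-selective Julia–Kocienski olefination with 5-(ethylsulfonyl)-1-phenyl-1H-tetrazole (KN(SiMe3)2, 2.2 equiv, DME, −60 °C → rt) comes back to the route at the target 13.

**Further compounds**

F1 | step 2 | (R)-4-(2-hydroxypropanoyl)-2,6-dimethoxyphenyl acetate | C[C@@H](O)C(=O)c1cc(OC)c(OC(C)=O)c(OC)c1
F2 | step 2 | (S)-4-(2-chloropropanoyl)-2,6-dimethoxyphenyl acetate | C[C@H](Cl)C(=O)c1cc(OC)c(OC(C)=O)c(OC)c1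
F3 | step 3 | (S)-1-(4-acetoxy-3,5-dimethoxyphenyl)-1-oxopropan-2-yl methanesulfonate | C[C@H](OS(C)(=O)=O)C(=O)c1cc(OC)c(OC(C)=O)c(OC)c1
F4 | step 4 | 4-[(2R)-2-[4-(dimethoxymethyl)-2-hydroxy-6-methoxyphenoxy]propanoyl]-2,6-dimethoxyphenyl acetate | C[C@@H](Oc1c(O)cc(C(OC)OC)cc1OC)C(=O)c1cc(OC)c(OC(C)=O)c(OC)c1
F5 | step 4 | 4-[(1RS,2R)-2-[4-(dimethoxymethyl)-2-hydroxy-6-methoxyphenoxy]-1-hydroxypropyl]-2,6-dimethoxyphenol | C[C@@H](Oc1c(O)cc(C(OC)OC)cc1OC)C(O)c1cc(OC)c(O)c(OC)c1
F6 | step 4 | (2R,3R)-2-(4-hydroxy-3,5-dimethoxyphenyl)-5-methoxy-3-methyl-2,3-dihydro-1,4-benzodioxine-7-carbaldehyde | O=Cc1cc(OC)c2c(c1)O[C@H](c1cc(OC)c(O)c(OC)c1)[C@@H](C)O2
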